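## Structural features

The target is an open-chain bis(bibenzyl) with four benzene rings: ring A (3-hydroxyphenyl), ring B (1,4-phenylene), ring C (a 1,2,4-trisubstituted phenol) and ring D (a 3-substituted catechol). They are joined A–CH2CH2–B, B–O–C (diaryl ether) and C–CH2CH2–D. Ring C carries its hydroxyl next to the ring B aryloxy group, and the CH2 of the C–D bridge sits para to that hydroxyl and meta to the ether oxygen. Ring D carries the bridge at C1 and hydroxyls at C2 and C3. The molecule has no stereocentre, so there are no neighbouring stereocentres and nothing to control in three dimensions. The catechol and the ortho-aryloxyphenol are oxidised easily in air, especially under base, so all four hydroxyls should be released last; among the intermediates, the quinone monoketal and the quinol ketal are acid-labile. The real difficulty is regiochemical: ring C must receive the ether oxygen ortho and the carbon chain para to the same hydroxyl, and the four rings must be assembled unsymmetrically. The key step exploits the ring C carbon para to the hydroxyl. In the phenol this carbon is nucleophilic, but in the 4,4-dimethoxycyclohexadienone made from the corresponding 4-methoxyphenol it is the only carbonyl carbon, so its bond to the bridge CH2 can be formed with a carbanion and the arene restored afterwards.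

## Logic of the disconnections

18 to 17: the three O–CH3 bonds on rings A and D are restored. This keeps the oxidisable phenols masked until the end and leaves ring C as the only free phenol. The forward step must cleave three aryl methyl ethers without touching the diaryl ether.

17 to 15 (through 16): no skeletal bond is cut. Ring C is written in dearomatised form, with a hydroxyl returned to the chain-bearing carbon and the phenolic carbon expressed as a dimethyl ketal. This turns the chain-bearing carbon into a former carbonyl carbon, which is what allows the next cut. The forward step must hydrolyse the ketal before the tertiary carbinol ionises, and the two-electron reduction must expel only that hydroxyl.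

15 to 10 and 14: the bond between the carbinol carbon of ring C and the CH2 of the C–D bridge is cut. This is the most convergent cut, giving an A–B–C half and a ring D half with its complete two-carbon bridge. The forward step must be a clean 1,2-addition to a cross-conjugated dienone that also offers two β-carbons and a ketal.

14 to 13 to 12 to 11: the C–Mg, C–Br and C–O bonds at the chain terminus are traced back to a carboxyl group. Both bridge carbons and the complete ring D oxygen pattern are then bought in 11. The forward steps are a chemoselective acid reduction and a neutral bromination that does not eliminate to the styrene.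

10 to 9: one C–OCH3 bond of the ketal is cut and the carbonyl is returned to a phenol. The dearomatised electrophile becomes an ordinary para-methoxyphenol. The forward oxidation must trap methanol at the methoxy-bearing para carbon only.

9 to 7 (through 8): the phenolic C–O bond is traced back to a C–CHO bond. The oxygen and carbon pattern of ring C then matches commercial 6. The forward oxidation requires selective aryl migration, which the para-methoxy group favours.

7 to 5 and 6: the diaryl ether bond between the oxygen and ring B is cut, leaving the oxygen on ring C where it already exists as a phenol. This divides the A–B–C half into a bromide and a commodity phenol. The forward step is a C–O coupling of an unactivated aryl bromide in the presence of an aldehyde.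

5 to 4 to 1 and 2 (through 3): a double bond is reintroduced into the A–B bridge and its central C–C bond is cut. Two commercial one-ring pieces result. The forward sequence is an olefination followed by saturation that must not remove the bromine needed in 5.

## Other disconnections considered

Alternative 1: Ring A is taken apart into the 1,3-bis(trimethylsilyloxy)diene of methyl acetoacetate A3 and the β-keto acetal A2, which already carries rings B, C and D. In the forward direction TiCl4 would ionise the acetal, the diene terminus would attack it, and the diene C2 would close onto the ketone. Aromatisation would give the methyl 6-alkylsalicylate A1, after which ester hydrolysis, decarboxylation and demethylation of rings C and D would still be needed.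
- In favour: the meta relation between hydroxyl and chain on ring A follows from the mechanism, and the ring A phenol arrives unprotected. The sequence parallels the biogenetic relation between lunularic-acid-type acids and their decarboxylated phenols. Because A1 is itself such an acid, this plan is better for reaching carboxylated congeners.
- Against: ring A is the simplest ring and can be bought as a 3-methoxybenzyl unit, so a two-bond ring construction is spent on a commodity. A2 must already contain the diaryl ether and the ring C pattern, so the hard problems are left unsolved. A2 needs several homologation steps, and TiCl4 next to three electron-rich arenes invites Friedel–Crafts side reactions.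
- Comparison: both key steps are known reaction classes and are about equal in mechanistic reliability. Alternative 1 fixes a regiochemistry that purchase already fixes, and it is longer by the preparation of A2 plus hydrolysis and decarboxylation.

Alternative 2: Two C–C bonds of ring B are cut, leading to methyl coumalate A6 and the ring C aryl ethynyl ether A5. On heating, the electron-rich alkyne would add across C3 and C6 of the electron-poor pyrone, with the alkyne CH bonding to C6 and the oxygen-bearing carbon to C3. Loss of CO2 from the bridged adduct would give the methyl 4-aryloxybenzoate A4.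
- In favour: polarity matching guarantees the para pattern, and the ether oxygen arrives already bonded to ring C, so no metal-mediated C–O coupling of an unactivated bromide is needed; on that point this plan is the better one. The ester of A4 also allows ring A to be varied late, which equals or exceeds the chosen plan for analogue work.
- Against: ring B is a plain para-phenylene available for almost nothing. A5 needs two steps from the ring C–D phenol and is a labile ynol ether that must survive the cycloaddition temperature. The ester of A4 must be reduced, olefinated and hydrogenated to build the A–B bridge. The ring C–D phenol behind A5 still needs its own solution to the para-alkylation problem.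
- Comparison: Alternative 2 answers the diaryl ether, which costs one copper-catalysed step in the chosen plan, and leaves the ring C problem open. It is longer by roughly five operations, though comparable in convergence.

Alternative 3: The C3–O bond of ring D is cut, leading back to the monophenol A8, in which ring D is a 2-alkylphenol and rings A and C are methylated. IBX would oxidise the only free ortho carbon of that phenol to the ortho-quinone A9, and Na2S2O4 in the work-up would reduce it to the catechol A7.
- In favour: only one ortho position is open, so the regiochemistry is unambiguous, and ring D enters as a simpler unit. The monophenol congener and the catechol both come from one intermediate, so this plan is better for divergence to ring D analogues. A late hydroxylation also plausibly mirrors biogenesis.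
- Against: A8 needs one phenol free while two others are masked, so an orthogonal protecting group and an extra deprotection are required. IBX can also attack the four benzylic methylenes, and A9 is an electrophilic, easily dimerised intermediate. A7 still carries two methyl ethers, so the Lewis acid demethylation is not saved.
- Comparison: Alternative 3 is an endgame adjustment, not a skeleton strategy. It solves neither ring C nor the diaryl ether, and it adds two or three operations to install an oxygen that (2,3-dimethoxyphenyl)acetic acid supplies from the outset. It is the equal of the chosen plan only in revealing the catechol at a late stage.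

Key step: step 8

Remark on the chemistry: the target is achiral. The olefin geometry of 4 and the racemic carbinol centres of 15 and 16 are all erased later, so no configuration needs to be controlled. The atom mapping is: phenolic carbon of 9 → carbonyl carbon of 10 → chain-bearing carbon of ring C; methoxy-bearing carbon of 9 → ketal carbon → hydroxyl-bearing carbon, with the aryloxy carbon beside it. This is consistent with the target.

## Route

Step 1
Reactants: 1 3-methoxybenzyl bromide; 2 4-bromobenzaldehyde
Product: 4 (E/Z)-1-bromo-4-[2-(3-methoxyphenyl)ethenyl]benzene, via phosphonium bromide 3 (not isolated)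
Conditions: PPh3, MeCN, reflux; then 2, K2CO3, 18-crown-6 (cat.), reflux
Reagents that add atoms: none
Why: PPh3 is quaternised by the benzylic bromide (SN2) to salt 3, carbonate deprotonates it to a semi-stabilised ylide, and Wittig olefination of the non-enolisable aldehyde follows. The E/Z mixture is acceptable because step 2 saturates the double bond, and the aryl bromide is inert here.

Step 2
Reactants: 4 (E/Z)-1-bromo-4-[2-(3-methoxyphenyl)ethenyl]benzene
Product: 5 1-bromo-4-[2-(3-methoxyphenyl)ethyl]benzene
Conditions: TsNHNH2, NaOAc, THF/H2O, reflux
Reagents that add atoms: none
Why: Diimide, released by base-assisted fragmentation of tosylhydrazide, transfers H2 to the C=C bond through a concerted cyclic transition state (diimide reduction). Unlike hydrogenation over palladium it cannot cleave the aryl C–Br bond needed in step 3.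

Step 3
Reactants: 5 1-bromo-4-[2-(3-methoxyphenyl)ethyl]benzene; 6 isovanillin (3-hydroxy-4-methoxybenzaldehyde)
Product: 7 4-methoxy-3-{4-[2-(3-methoxyphenyl)ethyl]phenoxy}benzaldehyde
Conditions: CuI (10 mol%), N,N-dimethylglycine hydrochloride (30 mol%), Cs2CO3, 1,4-dioxane, 100 °C
Reagents that add atoms: none
Why: This is a ligand-accelerated Ullmann diaryl ether synthesis: the caesium phenoxide of 6 binds monovalent copper, the aryl bromide adds oxidatively, and C–O reductive elimination gives 7. The tertiary amino acid ligand cannot condense with the aldehyde, and the hydroxyl of 6, meta to the formyl group, remains nucleophilic enough.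

Step 4
Reactants: 7 4-methoxy-3-{4-[2-(3-methoxyphenyl)ethyl]phenoxy}benzaldehyde
Product: 9 4-methoxy-3-{4-[2-(3-methoxyphenyl)ethyl]phenoxy}phenol, via aryl formate 8 (not isolated)
Conditions: mCPBA, CH2Cl2, 0 °C to rt; aq. NaHCO3/Na2S2O3 wash; then K2CO3 (cat.), MeOH, rt
Reagents that add atoms: meta-chloroperoxybenzoic acid (mCPBA), OOC(=O)c1cccc(Cl)c1
Why: In this Baeyer–Villiger (Dakin-type) oxidation the peracid adduct of the aldehyde rearranges with migration of the electron-rich para-methoxyaryl group to formate 8, which catalytic carbonate in methanol transesterifies to 9. The peracid is washed out before the phenol is released, so the oxidisable phenol never meets the oxidant.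

Step 5
Reactants: 9 4-methoxy-3-{4-[2-(3-methoxyphenyl)ethyl]phenoxy}phenol
Product: 10 4,4-dimethoxy-3-{4-[2-(3-methoxyphenyl)ethyl]phenoxy}cyclohexa-2,5-dien-1-one
Conditions: PhI(OAc)2, MeOH, 0 °C; NaHCO3 quench
Reagents that add atoms: methanol, CO
Why: This is the oxidative dearomatisation of a para-methoxyphenol by a trivalent iodine reagent: ligand exchange at iodine and loss of PhI give a phenoxonium-type species that methanol captures at the methoxy-stabilised para carbon. The anisole ring and the alkylphenyl ether ring are not oxidised at 0 °C.

Step 6
Reactants: 11 (2,3-dimethoxyphenyl)acetic acid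
Product: 12 2-(2,3-dimethoxyphenyl)ethanol
Conditions: BH3·THF, THF, 0 °C to rt; H2O quench
Reagents that add atoms: none
Why: Borane reduces the carboxylic acid through its acyloxyborane to the primary alcohol and leaves the aryl methyl ethers untouched (chemoselective borane reduction).

Step 7
Reactants: 12 2-(2,3-dimethoxyphenyl)ethanol
Product: 13 1-(2-bromoethyl)-2,3-dimethoxybenzene
Conditions: CBr4, PPh3, CH2Cl2, 0 °C to rt
Reagents that add atoms: carbon tetrabromide, BrC(Br)(Br)Br
Why: In the Appel reaction the alkoxyphosphonium ion is displaced by bromide in an SN2 step at the primary carbon. The neutral conditions avoid ether cleavage and elimination to the styrene.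

Step 8
Reactants: 13 1-(2-bromoethyl)-2,3-dimethoxybenzene; 10 4,4-dimethoxy-3-{4-[2-(3-methoxyphenyl)ethyl]phenoxy}cyclohexa-2,5-dien-1-one
Product: 15 racemic 1-[2-(2,3-dimethoxyphenyl)ethyl]-4,4-dimethoxy-3-{4-[2-(3-methoxyphenyl)ethyl]phenoxy}cyclohexa-2,5-dien-1-ol, via Grignard reagent 14 (not isolated)
Conditions: 13, Mg turnings (I2 cat.), THF, rt to 40 °C; add to 10, THF, −78 to −40 °C; sat. aq. NH4Cl
Reagents that add atoms: none
Why: Magnesium inserts into the primary C–Br bond of 13 to give 14, whose carbanionic CH2 adds 1,2 to the single free carbonyl of 10 after magnesium coordinates the carbonyl oxygen, and NH4Cl protonates the resulting alkoxide to the tertiary, doubly allylic carbinol 15. The closest known reaction type is the 1,2-addition of alkyllithium and Grignard reagents to quinone monoketals and to vinylogous esters. No ring is closed; one C–C bond is formed, between the ring C carbon and the terminal CH2 of the bridge. The carbinol carbon is a new stereocentre that forms as the racemate because the two faces of the planar dienone are enantiotopic; no control is needed because this carbon returns to sp2 in step 9. The selectivity required is carbonyl attack in preference to conjugate addition, attack at the ketal or displacement of the aryloxy group. The substrate secures it: one β-carbon carries the donating aryloxy group, which lowers its electrophilicity and would have to become fully substituted, the other lies next to the quaternary dimethoxy carbon, and a hard, non-stabilised alkylmagnesium at −78 °C attacks the carbonyl carbon under charge control. The dienone has no α-hydrogen, so enolisation cannot compete, and the ketal, the diaryl ether and the aryl methyl ethers are inert to the reagent. The cold, buffered quench keeps the acid-labile ketal and carbinol intact for isolation on triethylamine-deactivated silica.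

Step 9
Reactants: 15 racemic 1-[2-(2,3-dimethoxyphenyl)ethyl]-4,4-dimethoxy-3-{4-[2-(3-methoxyphenyl)ethyl]phenoxy}cyclohexa-2,5-dien-1-ol
Product: 17 4-[2-(2,3-dimethoxyphenyl)ethyl]-2-{4-[2-(3-methoxyphenyl)ethyl]phenoxy}phenol, via para-quinol 16 (not isolated)
Conditions: AcOH/H2O/THF (3:1:1), rt; then Zn dust, 50 °C
Reagents that add atoms: water, O
Why: Aqueous acetic acid ionises the dimethyl ketal to a methoxy-stabilised oxocarbenium ion that water converts into para-quinol 16 (ketal hydrolysis). Zinc then transfers two electrons to the cross-conjugated dienone, and the dienolate expels the hydroxide on the sp3 carbon, which is aligned with the π-system, to give the phenol (reductive aromatisation of a para-quinol). The aryloxy group sits on an sp2 carbon with its C–O bond in the ring plane and is not cleaved; the racemic carbinol centre disappears here.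

Step 10
Reactants: 17 4-[2-(2,3-dimethoxyphenyl)ethyl]-2-{4-[2-(3-methoxyphenyl)ethyl]phenoxy}phenol
Product: 18 3-[2-(4-hydroxy-3-{4-[2-(3-hydroxyphenyl)ethyl]phenoxy}phenyl)ethyl]benzene-1,2-diol (target)
Conditions: BBr3 (excess), CH2Cl2, −78 °C to rt; then ice/H2O, argon
Reagents that add atoms: none
Why: In this Lewis acid demethylation BBr3 coordinates each of the three methoxy oxygens and bromide attacks the methyl carbon. The diaryl ether has no sp3 carbon on oxygen and the bibenzyl bridges are inert, so hydrolysis of the aryl borates releases the tetraphenol, which is handled under argon because the catechol is oxidisable.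

## Compound list

1 | 3-methoxybenzyl bromide | COc1cccc(CBr)c1 | starting material
2 | 4-bromobenzaldehyde | O=Cc1ccc(Br)cc1 | starting material
3 | (3-methoxybenzyl)triphenylphosphonium bromide | COc1cccc(C[P+](c2ccccc2)(c2ccccc2)c2ccccc2)c1.[Br-] | intermediate (not isolated)
4 | (E/Z)-1-bromo-4-[2-(3-methoxyphenyl)ethenyl]benzene, mixture of olefin isomers | COc1cccc(C=Cc2ccc(Br)cc2)c1 | intermediate
5 | 1-bromo-4-[2-(3-methoxyphenyl)ethyl]benzene | COc1cccc(CCc2ccc(Br)cc2)c1 | intermediate
6 | isovanillin (3-hydroxy-4-methoxybenzaldehyde) | COc1ccc(C=O)cc1O | starting material
7 | 4-methoxy-3-{4-[2-(3-methoxyphenyl)ethyl]phenoxy}benzaldehyde | COc1ccc(C=O)cc1Oc1ccc(CCc2cccc(OC)c2)cc1 | intermediate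
8 | 4-methoxy-3-{4-[2-(3-methoxyphenyl)ethyl]phenoxy}phenyl formate | COc1ccc(OC=O)cc1Oc1ccc(CCc2cccc(OC)c2)cc1 | intermediate (not isolated)
9 | 4-methoxy-3-{4-[2-(3-methoxyphenyl)ethyl]phenoxy}phenol | COc1ccc(O)cc1Oc1ccc(CCc2cccc(OC)c2)cc1 | intermediate
10 | 4,4-dimethoxy-3-{4-[2-(3-methoxyphenyl)ethyl]phenoxy}cyclohexa-2,5-dien-1-one | COC1(OC)C=CC(=O)C=C1Oc1ccc(CCc2cccc(OC)c2)cc1 | intermediate
11 | (2,3-dimethoxyphenyl)acetic acid | COc1cccc(CC(=O)O)c1OC | starting material
12 | 2-(2,3-dimethoxyphenyl)ethanol | COc1cccc(CCO)c1OC | intermediate
13 | 1-(2-bromoethyl)-2,3-dimethoxybenzene | COc1cccc(CCBr)c1OC | intermediate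
14 | [2-(2,3-dimethoxyphenyl)ethyl]magnesium bromide | COc1cccc(CC[Mg]Br)c1OC | intermediate (not isolated)
15 | racemic 1-[2-(2,3-dimethoxyphenyl)ethyl]-4,4-dimethoxy-3-{4-[2-(3-methoxyphenyl)ethyl]phenoxy}cyclohexa-2,5-dien-1-ol | COC1(OC)C=CC(O)(CCc2cccc(OC)c2OC)C=C1Oc1ccc(CCc2cccc(OC)c2)cc1 | intermediate
16 | racemic 4-[2-(2,3-dimethoxyphenyl)ethyl]-4-hydroxy-2-{4-[2-(3-methoxyphenyl)ethyl]phenoxy}cyclohexa-2,5-dien-1-one | O=C1C=CC(O)(CCc2cccc(OC)c2OC)C=C1Oc1ccc(CCc2cccc(OC)c2)cc1 | intermediate (not isolated)
17 | 4-[2-(2,3-dimethoxyphenyl)ethyl]-2-{4-[2-(3-methoxyphenyl)ethyl]phenoxy}phenol | COc1cccc(CCc2ccc(Oc3cc(CCc4cccc(OC)c4OC)ccc3O)cc2)c1 | intermediate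
18 | 3-[2-(4-hydroxy-3-{4-[2-(3-hydroxyphenyl)ethyl]phenoxy}phenyl)ethyl]benzene-1,2-diol (achiral) | Oc1cccc(CCc2ccc(Oc3cc(CCc4cccc(O)c4O)ccc3O)cc2)c1 | target

## Step count and least certain steps

Total: 10 steps from commercial materials. Longest linear sequence: 8 steps (steps 1, 2, 3, 4, 5, 8, 9 and 10). The ring D branch (steps 6 and 7) joins at step 8.

Step 8 (key step). The most likely failure is diversion of the alkylmagnesium away from carbonyl addition. Possible causes are single-electron transfer to the quinoid acceptor, β-hydride delivery from the phenethyl reagent (reducing the dienone), or conjugate addition followed by loss of methoxide and rearomatisation. Sluggish attack on the vinylogous-ester carbonyl would favour all three. The fallback sets out from 10 and replaces the sp3 carbanion by an acetylide, which has no β-hydrogen and is a small, reliably 1,2-selective nucleophile. 1-Ethynyl-2,3-dimethoxybenzene F1 is made from 2,3-dimethoxybenzaldehyde by Seyferth–Gilbert homologation with dimethyl (1-diazo-2-oxopropyl)phosphonate, K2CO3 and MeOH. It is deprotonated with n-BuLi in THF at −78 °C and added to 10 to give the propargylic quinol ketal F2. Aqueous acetic acid and then zinc, as in step 9, lead through the alkynyl quinol F3 to the diarylalkyne phenol F4. Hydrogenation (H2, Pd/C, EtOAc) saturates the triple bond and rejoins the route at 17.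

Step 9. Two processes threaten it. The first is ionisation of the tertiary, doubly allylic hydroxyl before the ketal, which would lead to transposition with loss of the aryloxy group in the manner of a vinylogous ester. The second is electron transfer that partly saturates the enone instead of expelling hydroxide. The fallback sets out from 15 and separates the two events. 15 is hydrolysed under buffered two-phase conditions (oxalic acid on wet silica, CH2Cl2) and 16 is isolated. Luche reduction (NaBH4, CeCl3·7H2O, MeOH, −20 °C) then gives 1-[2-(2,3-dimethoxyphenyl)ethyl]-3-{4-[2-(3-methoxyphenyl)ethyl]phenoxy}cyclohexa-2,5-diene-1,4-diol F5 as a mixture of diastereomers. A catalytic amount of TsOH in CH2Cl2 ionises the tertiary carbinol, which the vinylogous aryloxy group stabilises, and loss of the proton from the secondary carbinol carbon aromatises the ring. This redox-neutral reduction–dehydration rejoins the route at 17.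

Step 3. The coupling may stall through slow oxidative addition of the electron-neutral bromide, sequestration of copper by the ortho-methoxyphenoxide, or base-induced degradation of the aldehyde at 100 °C. The fallback sets out from 5 and reverses the roles in an oxidative coupling at room temperature. Bromine–lithium exchange (n-BuLi, THF, −78 °C), B(OiPr)3 and acidic work-up give {4-[2-(3-methoxyphenyl)ethyl]phenyl}boronic acid F6. Chan–Lam coupling with 6 (Cu(OAc)2, pyridine, 4 Å molecular sieves, CH2Cl2, air), mediated by divalent copper, rejoins the route at 7.

Step 5. The risks are over-oxidation, methanol capture at an ortho carbon, and hydrolysis of the new ketal to the quinone during work-up or chromatography. The fallback sets out from 9 and reaches the monoketal without a phenol oxidation. Methylation (MeI, K2CO3, acetone) gives 1,4-dimethoxy-2-{4-[2-(3-methoxyphenyl)ethyl]phenoxy}benzene F7. Anodic oxidation (Pt anode, KOH/MeOH, 0 °C) gives the quinone bisketal 3,3,6,6-tetramethoxy-1-{4-[2-(3-methoxyphenyl)ethyl]phenoxy}cyclohexa-1,4-diene F8. Brief treatment with aqueous acetic acid in acetone at 0 °C hydrolyses the ketal remote from the aryloxy carbon, because only that ionisation is stabilised by the vinylogous aryloxy group, and rejoins the route at 10.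

## Further compounds

F1 | step 8 | 1-ethynyl-2,3-dimethoxybenzene | COc1cccc(C#C)c1OC
F2 | step 8 | racemic 1-[(2,3-dimethoxyphenyl)ethynyl]-4,4-dimethoxy-3-{4-[2-(3-methoxyphenyl)ethyl]phenoxy}cyclohexa-2,5-dien-1-ol | COC1(OC)C=CC(O)(C#Cc2cccc(OC)c2OC)C=C1Oc1ccc(CCc2cccc(OC)c2)cc1
F3 | step 8 | racemic 4-[(2,3-dimethoxyphenyl)ethynyl]-4-hydroxy-2-{4-[2-(3-methoxyphenyl)ethyl]phenoxy}cyclohexa-2,5-dien-1-one | O=C1C=CC(O)(C#Cc2cccc(OC)c2OC)C=C1Oc1ccc(CCc2cccc(OC)c2)cc1
F4 | step 8 | 4-[(2,3-dimethoxyphenyl)ethynyl]-2-{4-[2-(3-methoxyphenyl)ethyl]phenoxy}phenol | COc1cccc(CCc2ccc(Oc3cc(C#Cc4cccc(OC)c4OC)ccc3O)cc2)c1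
F5 | step 9 | 1-[2-(2,3-dimethoxyphenyl)ethyl]-3-{4-[2-(3-methoxyphenyl)ethyl]phenoxy}cyclohexa-2,5-diene-1,4-diol (mixture of diastereomers) | OC1C=CC(O)(CCc2cccc(OC)c2OC)C=C1Oc1ccc(CCc2cccc(OC)c2)cc1
F6 | step 3 | {4-[2-(3-methoxyphenyl)ethyl]phenyl}boronic acid | COc1cccc(CCc2ccc(B(O)O)cc2)c1
F7 | step 5 | 1,4-dimethoxy-2-{4-[2-(3-methoxyphenyl)ethyl]phenoxy}benzene | COc1ccc(OC)c(Oc2ccc(CCc3cccc(OC)c3)cc2)c1
F8 | step 5 | 3,3,6,6-tetramethoxy-1-{4-[2-(3-methoxyphenyl)ethyl]phenoxy}cyclohexa-1,4-diene | COC1(OC)C=CC(OC)(OC)C(Oc2ccc(CCc3cccc(OC)c3)cc2)=C1
A1 | alternative 1 | methyl 2-[2-(4-{5-[2-(2,3-dimethoxyphenyl)ethyl]-2-methoxyphenoxy}phenyl)ethyl]-6-hydroxybenzoate | COC(=O)c1c(O)cccc1CCc1ccc(Oc2cc(CCc3cccc(OC)c3OC)ccc2OC)cc1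
A2 | alternative 1 | 5-(4-{5-[2-(2,3-dimethoxyphenyl)ethyl]-2-methoxyphenoxy}phenyl)-1,1-dimethoxypentan-3-one | COC(OC)CC(=O)CCc1ccc(Oc2cc(CCc3cccc(OC)c3OC)ccc2OC)cc1
A3 | alternative 1 | 1-methoxy-1,3-bis(trimethylsilyloxy)buta-1,3-diene | COC(O[Si](C)(C)C)=CC(=C)O[Si](C)(C)C
A4 | alternative 2 | methyl 4-{5-[2-(2,3-dimethoxyphenyl)ethyl]-2-methoxyphenoxy}benzoate | COC(=O)c1ccc(Oc2cc(CCc3cccc(OC)c3OC)ccc2OC)cc1
A5 | alternative 2 | 4-[2-(2,3-dimethoxyphenyl)ethyl]-2-(ethynyloxy)-1-methoxybenzene | C#COc1cc(CCc2cccc(OC)c2OC)ccc1OC
A6 | alternative 2 | methyl coumalate (methyl 2-oxo-2H-pyran-5-carboxylate) | COC(=O)C1=COC(=O)C=C1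
A7 | alternative 3 | 3-[2-(4-methoxy-3-{4-[2-(3-methoxyphenyl)ethyl]phenoxy}phenyl)ethyl]benzene-1,2-diol | COc1cccc(CCc2ccc(Oc3cc(CCc4cccc(O)c4O)ccc3OC)cc2)c1
A8 | alternative 3 | 2-[2-(4-methoxy-3-{4-[2-(3-methoxyphenyl)ethyl]phenoxy}phenyl)ethyl]phenol | COc1cccc(CCc2ccc(Oc3cc(CCc4ccccc4O)ccc3OC)cc2)c1
A9 | alternative 3 | 3-[2-(4-methoxy-3-{4-[2-(3-methoxyphenyl)ethyl]phenoxy}phenyl)ethyl]cyclohexa-3,5-diene-1,2-dione | COc1cccc(CCc2ccc(Oc3cc(CCC4=CC=CC(=O)C4=O)ccc3OC)cc2)c1
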